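(The numbers of this flask are made up.)

You read south and south-west at 30 s and east at steady state, with 30 s in it on average, so what counts is how old the target in each flask is when you read it.

| flask | starting material | protic impurity | time | remark |
|---|---|---|---|---|
| south | 0.0020 M (fed, over 24.0 s) | 2.00 mM | 30 s | a stirred flask in which starting material is dosed at a steady rate over 24.0 s without added volume, worked up at 30 s |
| south-west | 0.0020 M | 2.00 mM | 30 s | everything together in a closed stirred flask, run for 30 s |
| east | 0.0020 M | 2.00 mM |  | a single well-mixed tank run continuously and read at steady state, 30 s in it on average |

    2 starting material → self-condensation product (k1 = 190 /M/s)
    starting material + protic impurity → quenched substrate (k2 = 590 /M/s)
    starting material ⇌ target (K3 = 25, k3 = 0.37 /s)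
    target ⇌ isomer of the product (K4 = 1.7, k4 = 0.11 /s)

- percentages count the starting material that a species holds: one self-condensation product counts as two
- a doubled species enters its step squared and goes two at a time
- the stated concentrations are those of everything mixed, before any reaction; amounts are the same in each set-up
- the feed brings no volume worth counting
- run time (south): 30 s

* the set-up with the highest share of target in all that became target or isomer of the product, at the outlet or at the end ("none" if the first two lie within 2 percentage points) (south / south-west / east / none)
* share of target in all that became target or isomer of the product, at the outlet or at the end, south
* share of target in all that became target or isomer of the product, at the outlet or at the end, south-west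
* share of target in all that became target or isomer of the product, at the outlet or at the end, east

Carry the relaxation time, 5.72 s, which is one over the sum of the forward and back constants of target ⇌ isomer of the product. Fresh target holds the full share, and the gap down to the equilibrium share 37.0% shrinks as the exponential of minus its age over the relaxation time. So you average that decay over the ages in each flask. Starting material reaches target with a forward half-life of 1.87 s, shorter than the relaxation time, so I date each portion from when it enters.

In south-west every portion is 30 s old, which gives 37.4%. In south the ages spread evenly from 6.00 s to 30 s, which gives 42.2%. In east the ages spread exponentially about a mean of 30 s, which gives 47.1%. My pick is east.

The forecast names east, with 43.6% for south, 36.2% for south-west and 47.1% for east, the share being “set by how long the material has spent” in that step. Its south figure stands above mine, and its south-west figure stands below mine.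

The simulation gives east, with 44.0% for south, 36.3% for south-west and 47.1% for east.

In south-west the forward half-life of target into isomer of the product, 6.3 s with the way back not counted, is short against 30 s. At 30.0 s that flask makes target at 0.414 of the rate at which it uses it up, each step taken net, and its age by then is 5.24 relaxation times. The same south-west flask read at 12 s is 2.10 relaxation times old, so the shrinking gap puts its share at 44.7%, and it reads 45.3%.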